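**Retrosynthetic overview**

- Megaphone numbering: ring A is C1 (quaternary), C2 (CH2), C3 (CH–OMe), C4=C5, C6 (C=O); the side chain is C8 (CH–Me) and C7 (carbinol bearing the trimethoxyphenyl ring); the allyl group is C9–C11.
- Feature the strategy rests on: C1–C6 of ring A carry the oxygen pattern of a 2-allyl-4-methoxyphenol (C6 phenol carbon, C3 para methoxy carbon, C1 allyl-bearing ortho carbon) and C7–C8 that of a propenylarene, so C1–C8 is the junction of an oxidised phenol ortho carbon with a styrene β-carbon.
- Key disconnection: C1–C8 and C7–O of dienone 14 lead back to bromophenol 5, (E)-isoelemicin 9 and acetic acid 10, joined in one anodic, chiral-iodoarene-relayed dearomatising step; the bromine occupies C5.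
- Endgame from 14: C3 enol ether to ketone, to (R)-carbinol, to methyl ether; C5–Br to C5–H; C7 acetate to alcohol. Precursors: 5 from 1 and 2 (O-allylation, Claisen); 9 from 6 and 7 (Grignard addition, dehydration).
- Ring order: no ring is closed anywhere; ring A is the dearomatised benzene ring of 1 and the aryl ring comes from 6.

Key step: step 5

Assumption: mediator 11 is taken as a purchasable chiral iodoarene, and the enantiomer used is the one whose shielding of the ring leads to 1S in 14; the sense of induction is not established.

**Route**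

Step 1
Reactants: 1 2-bromo-4-methoxyphenol; 2 allyl bromide
Product: 3 1-(allyloxy)-2-bromo-4-methoxybenzene
Conditions: K2CO3, acetone, reflux
Reagents that add atoms: none
Why: Williamson ether synthesis in which the phenoxide displaces bromide from the primary allylic carbon by SN2, with no stereocentre involved.

Step 2
Reactants: 3 1-(allyloxy)-2-bromo-4-methoxybenzene
Product: 5 2-allyl-6-bromo-4-methoxyphenol, via Claisen dienone 4 (not isolated)
Conditions: N,N-diethylaniline, 190 °C, argon
Reagents that add atoms: none
Why: Aromatic Claisen rearrangement, whose [3,3] shift ends productively only at the hydrogen-bearing ortho carbon before dienone 4 tautomerises to the phenol, leaving the bromine as the group that later blocks C5.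

Step 3
Reactants: 6 3,4,5-trimethoxybenzaldehyde; 7 ethylmagnesium bromide
Product: 8 1-(3,4,5-trimethoxyphenyl)propan-1-ol (racemic)
Conditions: THF, 0 °C to rt; then aq NH4Cl
Reagents that add atoms: none
Why: Grignard addition to a non-enolisable aryl aldehyde, giving a racemic carbinol whose stereocentre is removed in the next step.

Step 4
Reactants: 8 1-(3,4,5-trimethoxyphenyl)propan-1-ol
Product: 9 (E)-isoelemicin, (E)-1,2,3-trimethoxy-5-(prop-1-en-1-yl)benzene
Conditions: p-TsOH·H2O (2 mol%), toluene, reflux, Dean–Stark trap
Reagents that add atoms: none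
Why: Acid-catalysed E1 dehydration through the trimethoxybenzylic cation with removal of water, where conjugation and equilibration under the acid should favour the E alkene and low acid loading in dilute solution limits cationic dimerisation.

Step 5
Reactants: 5 2-allyl-6-bromo-4-methoxyphenol; 9 (E)-isoelemicin; 10 acetic acid
Product: 14 (1R,2S)-2-[(1S)-1-allyl-3-bromo-5-methoxy-2-oxocyclohexa-3,5-dien-1-yl]-1-(3,4,5-trimethoxyphenyl)propyl acetate, via diacetoxy-λ3-iodane 12 (not isolated), via aryloxy-λ3-iodane 13 (not isolated)
Conditions: (i) 11 (1.2 equiv) of the required handedness, AcOH/HFIP 1:4, Bu4NBF4, glassy-carbon anode, Pt cathode, divided cell, constant current, 2.2 F per mol of 11, 0 °C; (ii) anolyte added slowly to 5 and 9 (1.5 equiv) in CH2Cl2, −40 °C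
Reagents that add atoms: none
Why: Proposed new method: the trivalent iodine species 12 is made at the anode before the substrates are present, because 5 and 9 are both oxidised more easily than the iodoarene, and it exchanges one acetate for the phenol oxygen to give 13, whose ring is a phenoxenium equivalent with positive character at C1, C3 and C5; C8 of 9 then attacks C1 with release of 11, and the 3,4,5-trimethoxybenzylic C7 cation is taken up by acetate, so C1–C8 and C7–O are formed, three stereocentres are set and no ring is closed. The closest known reaction types are the anodic and hypervalent-iodine formal [3+2] couplings of 4-methoxyphenols with propenylarenes, in which the phenol oxygen closes onto C7, and the enantioselective dearomatisation of phenols by chiral iodoarenes; what is new is C–C bond formation at a substituted ortho carbon under control of the iodine-bound chiral ligand with capture of the cation by a third component. C1 is to be controlled by the lactamide arms on the iodine bound to the C6 oxygen, which in the chosen enantiomer should leave open the face from which C6, C1, C2 appear clockwise; C8 requires the compact approach with C7 and its aryl group over the ring, the methyl over the C2 edge and H toward C6, which stacking of the electron-rich arene on the cationic ring should favour; C7 follows from allylic 1,3-strain, which holds the C8–H bond in the plane of the benzylic cation so that acetate enters anti to the quaternary C1, equal to anti addition across the E alkene and giving 7R,8S. Attack at C1 and not at C5 or C3 is needed: the bromine encumbers C5 and also disfavours closure of the C7 cation onto C5, and adducts at the methoxy-bearing C3 can ionise again whereas the C1 adduct is quaternary and cannot rearomatise. Closure of the C6 oxygen onto C7 would give an oxocarbenium ion with no path to a neutral product and should reopen, which leaves acetate capture as the productive exit. The low temperature and the CH2Cl2-rich, weakly ionising medium are chosen to keep the phenol bound to iodine until the alkene attacks, since the face selectivity depends on it.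

Step 6
Reactants: 14 dienone acetate from step 5
Product: 15 (1R,2S)-2-[(1R)-1-allyl-3-bromo-2,5-dioxocyclohex-3-en-1-yl]-1-(3,4,5-trimethoxyphenyl)propyl acetate
Conditions: 1 M aq HCl, THF, 0 °C, directly on freshly prepared 14
Reagents that add atoms: water, O
Why: Enol ether hydrolysis by protonation at C2, hydration of the C3 oxocarbenium ion and loss of methanol, run cold and without storing 14 because 6-allylcyclohexa-2,4-dienones are prone to Cope shift and dimerisation, while the benzylic acetate should survive dilute acid at 0 °C.

Step 7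
Reactants: 15 bromo-enedione
Product: 16 (1R,2S)-2-[(1R,5R)-1-allyl-3-bromo-5-hydroxy-2-oxocyclohex-3-en-1-yl]-1-(3,4,5-trimethoxyphenyl)propyl acetate
Conditions: (S)-2-methyl-CBS-oxazaborolidine (20 mol%), catecholborane, toluene, −78 °C
Reagents that add atoms: none
Why: Corey–Bakshi–Shibata reduction, in which the C3 carbonyl (between CH2 and CH=) reacts before the C6 carbonyl (between quaternary C1 and brominated C5), the (S)-catalyst treats the alkene arm as the large group and delivers hydride to the ring face carrying the allyl group to set 3R with the hydroxyl cis to the C8 side chain, and catecholborane spares the terminal alkene.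

Step 8
Reactants: 16 allylic alcohol
Product: 17 (1R,2S)-2-[(1R,5R)-1-allyl-3-bromo-5-methoxy-2-oxocyclohex-3-en-1-yl]-1-(3,4,5-trimethoxyphenyl)propyl acetate
Conditions: Ag2O, MeI, 4 Å molecular sieves, MeCN, 40 °C, dark
Reagents that add atoms: iodomethane, CI
Why: Purdie methylation, a non-basic O-alkylation that avoids γ-deprotonation of the hydroxy enone and leaves the acetate, the vinyl bromide and all stereocentres untouched.

Step 9
Reactants: 17 bromo enone methyl ether
Product: 18 megaphone acetate, (1R,2S)-2-[(1R,5R)-1-allyl-5-methoxy-2-oxocyclohex-3-en-1-yl]-1-(3,4,5-trimethoxyphenyl)propyl acetate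
Conditions: Pd(PPh3)4 (5 mol%), Bu3SnH (1.2 equiv, slow addition), toluene, rt
Reagents that add atoms: none
Why: Palladium-catalysed hydrodehalogenation, in which zerovalent palladium inserts into the activated C5–Br bond of the α-bromoenone, tin hydride transfers hydride and reductive elimination gives the enone, conditions under which the isolated alkene, the benzylic acetate and the allylic ether should not react.

Step 10
Reactants: 18 megaphone acetate
Product: 19 megaphone, (4R,6R)-6-allyl-6-[(1R,2S)-1-hydroxy-1-(3,4,5-trimethoxyphenyl)propan-2-yl]-4-methoxycyclohex-2-en-1-one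
Conditions: K2CO3 (0.3 equiv), MeOH, 0 °C
Reagents that add atoms: none
Why: Base-catalysed transesterification of the acetate with methanol, safe from retro-aldol cleavage because the freed hydroxyl is γ and not β to the C6 carbonyl, with the low temperature limiting γ-deprotonation of the enone.

**Compound list**

1 | 2-bromo-4-methoxyphenol | COc1ccc(O)c(Br)c1 | starting material
2 | allyl bromide | C=CCBr | starting material
3 | 1-(allyloxy)-2-bromo-4-methoxybenzene | C=CCOc1ccc(OC)cc1Br | intermediate
4 | 6-allyl-2-bromo-4-methoxycyclohexa-2,4-dien-1-one (Claisen dienone, racemic, not isolated) | C=CCC1C=C(OC)C=C(Br)C1=O | intermediate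
5 | 2-allyl-6-bromo-4-methoxyphenol | C=CCc1cc(OC)cc(Br)c1O | intermediate
6 | 3,4,5-trimethoxybenzaldehyde | COc1cc(C=O)cc(OC)c1OC | starting material
7 | ethylmagnesium bromide | CC[Mg]Br | starting material
8 | 1-(3,4,5-trimethoxyphenyl)propan-1-ol (racemic) | CCC(O)c1cc(OC)c(OC)c(OC)c1 | intermediate
9 | (E)-isoelemicin | C/C=C/c1cc(OC)c(OC)c(OC)c1 | intermediate
10 | acetic acid | CC(=O)O | starting material
11 | 2,2'-[(2-iodo-1,3-phenylene)bis(oxy)]bis(N-mesitylpropanamide), mediator (one enantiomer of the C2-symmetric form; lactamide stereocentres left unspecified in the SMILES of 11–13) | CC(Oc1cccc(OC(C)C(=O)Nc2c(C)cc(C)cc2C)c1I)C(=O)Nc1c(C)cc(C)cc1C | starting material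
12 | diacetoxy-λ3-iodane of 11 (not isolated) | CC(Oc1cccc(OC(C)C(=O)Nc2c(C)cc(C)cc2C)c1I(OC(C)=O)OC(C)=O)C(=O)Nc1c(C)cc(C)cc1C | intermediate
13 | acetoxy(2-allyl-6-bromo-4-methoxyphenoxy)-λ3-iodane of 11 (not isolated) | C=CCc1cc(OC)cc(Br)c1OI(OC(C)=O)c1c(OC(C)C(=O)Nc2c(C)cc(C)cc2C)cccc1OC(C)C(=O)Nc1c(C)cc(C)cc1C | intermediate
14 | (1R,2S)-2-[(1S)-1-allyl-3-bromo-5-methoxy-2-oxocyclohexa-3,5-dien-1-yl]-1-(3,4,5-trimethoxyphenyl)propyl acetate | C=CC[C@]1([C@H](C)[C@@H](OC(C)=O)c2cc(OC)c(OC)c(OC)c2)C=C(OC)C=C(Br)C1=O | intermediate
15 | (1R,2S)-2-[(1R)-1-allyl-3-bromo-2,5-dioxocyclohex-3-en-1-yl]-1-(3,4,5-trimethoxyphenyl)propyl acetate | C=CC[C@]1([C@H](C)[C@@H](OC(C)=O)c2cc(OC)c(OC)c(OC)c2)CC(=O)C=C(Br)C1=O | intermediate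
16 | (1R,2S)-2-[(1R,5R)-1-allyl-3-bromo-5-hydroxy-2-oxocyclohex-3-en-1-yl]-1-(3,4,5-trimethoxyphenyl)propyl acetate | C=CC[C@]1([C@H](C)[C@@H](OC(C)=O)c2cc(OC)c(OC)c(OC)c2)C[C@@H](O)C=C(Br)C1=O | intermediate
17 | (1R,2S)-2-[(1R,5R)-1-allyl-3-bromo-5-methoxy-2-oxocyclohex-3-en-1-yl]-1-(3,4,5-trimethoxyphenyl)propyl acetate | C=CC[C@]1([C@H](C)[C@@H](OC(C)=O)c2cc(OC)c(OC)c(OC)c2)C[C@@H](OC)C=C(Br)C1=O | intermediate
18 | megaphone acetate | C=CC[C@]1([C@H](C)[C@@H](OC(C)=O)c2cc(OC)c(OC)c(OC)c2)C[C@@H](OC)C=CC1=O | intermediate
19 | megaphone | C=CC[C@]1([C@H](C)[C@@H](O)c2cc(OC)c(OC)c(OC)c2)C[C@@H](OC)C=CC1=O | target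

**Step count**

Total step count: 10. Longest linear sequence: 8 steps (1, 2, 5–10; the branch through 3 and 4 is equally long).

**Steps most likely to fail**

1. Step 5 (proposed new method). What may go wrong:
- The phenol may ionise away from iodine before the alkene arrives, which would erase the face selectivity.
- The alkene may approach in the wrong relative orientation and give the C1/C8 diastereomer.
- The C7 cation may close onto the C6 oxygen or onto C5 instead of being trapped by acetate.
- The propenylarene may be oxidised in competition with the phenol.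

Fallback by known chemistry, setting out from 8 and 1 and returning at 14; it builds C7 and C8 on an intact phenol and then dearomatises by C-allylation:
- Oxidation of 8 with MnO2 gives 1-(3,4,5-trimethoxyphenyl)propan-1-one F1.
- Bromination of 1 with NBS gives 2,6-dibromo-4-methoxyphenol F2, which TBSCl and imidazole convert to tert-butyl(2,6-dibromo-4-methoxyphenoxy)dimethylsilane F3.
- Palladium-catalysed α-arylation of F1 with an excess of F3 (Pd2(dba)3, XPhos, K3PO4, toluene, 80 °C) gives the racemic α-aryl ketone F4.
- Transfer hydrogenation with dynamic kinetic resolution (RuCl[(S,S)-TsDPEN](p-cymene), HCO2H/Et3N, DBU) should give the (1S,2S)-alcohol F5, with hydride entering anti to the C8 aryl group.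
- Mitsunobu esterification with acetic acid (PPh3, DIAD) inverts C7 and gives the (1R,2S)-acetate F6.
- TBAF buffered with AcOH frees the phenol F7.
- C-allylation of the sodium phenolate of F7 (NaH, toluene, 0 °C) with allyl bromide 2 at the alkyl-bearing ortho carbon gives 14, after separation from the O-allyl ether and the C1 epimer.

2. Step 7. What may go wrong: poor facial selectivity at C3, because the quaternary C1 may bias the ring more strongly than the catalyst, or reduction at C6. Fallback from 15 back to 16, using substrate control followed by inversion: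
- Luche reduction (NaBH4, CeCl3·7H2O, MeOH, −78 °C) is run on 15.
- Should it deliver the (5S)-hydroxy epimer F8, Mitsunobu reaction with chloroacetic acid (PPh3, DIAD) gives the (5R)-chloroacetate F9.
- Thiourea with NaHCO3 in EtOH cleaves F9 to 16 without touching the C7 acetate.

3. Step 9. What may go wrong: carbopalladation of the allyl alkene by the vinylpalladium intermediate, or conjugate reduction of the product enone by the tin hydride. Fallback from 17 back to 18, by conjugate reduction and elimination without palladium:
- [(Ph3P)CuH]6 in wet THF adds hydride at C4 and gives the saturated α-bromo ketone F10 as a mixture at the bromine-bearing carbon.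
- DBU in CH2Cl2 eliminates hydrogen bromide across C4–C5 to give 18.

**Further compounds**

F1 | step 5 | 1-(3,4,5-trimethoxyphenyl)propan-1-one | CCC(=O)c1cc(OC)c(OC)c(OC)c1
F2 | step 5 | 2,6-dibromo-4-methoxyphenol | COc1cc(Br)c(O)c(Br)c1
F3 | step 5 | tert-butyl(2,6-dibromo-4-methoxyphenoxy)dimethylsilane | COc1cc(Br)c(O[Si](C)(C)C(C)(C)C)c(Br)c1
F4 | step 5 | racemic 2-[3-bromo-2-(tert-butyldimethylsilyloxy)-5-methoxyphenyl]-1-(3,4,5-trimethoxyphenyl)propan-1-one | CC(C(=O)c1cc(OC)c(OC)c(OC)c1)c1cc(OC)cc(Br)c1O[Si](C)(C)C(C)(C)C
F5 | step 5 | (1S,2S)-2-[3-bromo-2-(tert-butyldimethylsilyloxy)-5-methoxyphenyl]-1-(3,4,5-trimethoxyphenyl)propan-1-ol | C[C@H]([C@H](O)c1cc(OC)c(OC)c(OC)c1)c1cc(OC)cc(Br)c1O[Si](C)(C)C(C)(C)C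
F6 | step 5 | (1R,2S)-2-[3-bromo-2-(tert-butyldimethylsilyloxy)-5-methoxyphenyl]-1-(3,4,5-trimethoxyphenyl)propyl acetate | C[C@H]([C@@H](OC(C)=O)c1cc(OC)c(OC)c(OC)c1)c1cc(OC)cc(Br)c1O[Si](C)(C)C(C)(C)C
F7 | step 5 | (1R,2S)-2-(3-bromo-2-hydroxy-5-methoxyphenyl)-1-(3,4,5-trimethoxyphenyl)propyl acetate | C[C@H]([C@@H](OC(C)=O)c1cc(OC)c(OC)c(OC)c1)c1cc(OC)cc(Br)c1O
F8 | step 7 | (1R,2S)-2-[(1R,5S)-1-allyl-3-bromo-5-hydroxy-2-oxocyclohex-3-en-1-yl]-1-(3,4,5-trimethoxyphenyl)propyl acetate | C=CC[C@]1([C@H](C)[C@@H](OC(C)=O)c2cc(OC)c(OC)c(OC)c2)C[C@H](O)C=C(Br)C1=O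
F9 | step 7 | (1R,2S)-2-[(1R,5R)-1-allyl-3-bromo-5-(chloroacetoxy)-2-oxocyclohex-3-en-1-yl]-1-(3,4,5-trimethoxyphenyl)propyl acetate | C=CC[C@]1([C@H](C)[C@@H](OC(C)=O)c2cc(OC)c(OC)c(OC)c2)C[C@@H](OC(=O)CCl)C=C(Br)C1=O
F10 | step 9 | (1R,2S)-2-[(1R,5R)-1-allyl-3-bromo-5-methoxy-2-oxocyclohexyl]-1-(3,4,5-trimethoxyphenyl)propyl acetate (either configuration at the bromine-bearing carbon) | C=CC[C@]1([C@H](C)[C@@H](OC(C)=O)c2cc(OC)c(OC)c(OC)c2)C[C@@H](OC)CC(Br)C1=O
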